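**Plan**
- **Ring C cuts:** The phenols at C5, C7 and C4' are unmasked last from benzyl ethers. Ring C is cut at O1–C2 and C2–C3, which gives a ring A acetophenone and a ring B benzaldehyde.
- **Ring B cuts:** Ring B is cut at C1'–C2' and C5'–C6'. It bears oxygen on four adjacent carbons (C2', C3', C4', C5') with C2' para to C5', and these are the four ring carbons of dimethyl squarate. C6', C1' and the formyl carbon (later C2) come from a three-carbon acrolein acetal unit.
- **Forward, ring B:** Vinyllithium addition to the squarate makes C5'–C6'. The C4' oxygen is marked with benzyl while it is the only vinylogous ester oxygen. Heating then breaks C2'–C5' of the four-membered ring and closes ring B by forming C1'–C2'.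
- **Forward, rings A and C:** Ring A is bought as phloroacetophenone. Aldol condensation joins the halves (C2–C3), oxidative cyclisation closes ring C (O1–C2), and hydrogenolysis ends the route.
- **Stereochemistry:** The target has no stereocentre. The quaternary centre of the cyclobutenones is racemic and becomes sp2 in the key step, and both E alkenes form under thermodynamic control and are consumed later.

Key step: step 4

Remark: primed locants are those of flavone ring B. In the cyclobutenones C1 is the carbonyl carbon and C4 the quaternary carbon. Every compound with one stereocentre is taken as the racemate.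

**Step 1**
Reactants: 1 3,3-diethoxyprop-1-yne
Product: 2 tributyl[(E)-3,3-diethoxyprop-1-enyl]stannane
Conditions: Bu3SnH (1.1 equiv), AIBN (5 mol %), neat, 90 °C; chromatography on Et3N-deactivated silica
Reagents that add atoms: tributyltin hydride, CCCC[SnH](CCCC)CCCC
Why: Radical-chain hydrostannylation of a terminal alkyne places tin on the terminal carbon, and reversible stannyl radical addition should drain the first-formed Z adduct into the more stable E isomer, which is separated from minor isomers.

**Step 2**
Reactants: 2 tributyl[(E)-3,3-diethoxyprop-1-enyl]stannane; 3 dimethyl squarate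
Product: 6 4-[(E)-3,3-diethoxyprop-1-enyl]-2,3,4-trimethoxycyclobut-2-en-1-one (racemic), via (E)-3,3-diethoxyprop-1-enyllithium 4 (not isolated), via lithium cyclobutenolate adduct 5 (not isolated)
Conditions: n-BuLi (1.0 equiv), THF, −78 °C; cannulated into 3, THF, −78 °C; MeOTf (1.5 equiv), −78 → 0 °C; aq NaHCO3
Reagents that add atoms: methyl triflate, COS(=O)(=O)C(F)(F)F
Why: Tin–lithium exchange keeps the E geometry, the vinyllithium adds 1,2 to one of the two equivalent squarate carbonyl groups, and O-methylation of the tertiary lithium alkoxide fixes the future C5' methoxy group, the new quaternary centre forming as a racemate that step 4 erases.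

**Step 3**
Reactants: 6 4-[(E)-3,3-diethoxyprop-1-enyl]-2,3,4-trimethoxycyclobut-2-en-1-one; 7 benzyl alcohol
Product: 8 3-(benzyloxy)-4-[(E)-3,3-diethoxyprop-1-enyl]-2,4-dimethoxycyclobut-2-en-1-one (racemic)
Conditions: 7 (10 equiv), n-BuLi (0.3 equiv), 4 Å MS, THF, −20 → 0 °C; pH 7 buffer
Reagents that add atoms: none
Why: Proposed new method: lithium benzyl oxide should add to C3, the beta carbon of the only vinylogous ester in 6, to give a C1 enolate that expels methoxide (conjugate addition–elimination), whereas the C2 and C4 methoxy groups have no such pathway; the excess of 7 and methanol uptake by the sieves pull the equilibrium, and the low temperature holds back ring opening of any carbonyl adduct; the closest known reaction types are the transesterification of dialkyl squarates with alcohols and the amine-for-alkoxide addition–elimination on squarate esters.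

**Step 4**
Reactants: 8 3-(benzyloxy)-4-[(E)-3,3-diethoxyprop-1-enyl]-2,4-dimethoxycyclobut-2-en-1-one
Product: 11 4-(benzyloxy)-2-hydroxy-3,5-dimethoxybenzaldehyde diethyl acetal, via dienylketene 9 (not isolated), via cyclohexadienone 10 (not isolated)
Conditions: toluene (0.02 M, degassed), 110 °C, Ar, base-washed glassware
Reagents that add atoms: none
Why: Heat cleaves the C1–C4 bond of 8 in a four-electron conrotatory opening to dienylketene 9, whose ketene carbon (future C2') bonds to the acetal-bearing alkene terminus (future C1') in a six-electron disrotatory electrocyclisation, and enolisation of cyclohexadienone 10 should give phenol 11. The closest known reaction type is the Moore rearrangement of squarate-derived 4-alkenyl-4-alkoxycyclobutenones to hydroquinone monoethers. Ring B is the only ring closed, as a six-membered carbocycle by 6π electrocyclic closure in which the ketene C=C is one end of the triene. No stereocentre survives, because the quaternary centre of 8 becomes sp2 C5' on opening and the single sp3 centre of 10 is lost on aromatisation. The step needs the alkenyl group to rotate inward, and the methoxy donor on the same carbon secures this by its pronounced preference for outward rotation, so the 3Z ketene that can cyclise is the one formed. Connectivity alone then places the C4 methoxy at C5', the C3 benzyloxy at C4', the C2 methoxy at C3' and the ketene oxygen as the only free hydroxyl at C2'.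

**Step 5**
Reactants: 11 4-(benzyloxy)-2-hydroxy-3,5-dimethoxybenzaldehyde diethyl acetal
Product: 12 4-(benzyloxy)-2,3,5-trimethoxybenzaldehyde diethyl acetal
Conditions: MeI, K2CO3, DMF, rt
Reagents that add atoms: methyl iodide, CI
Why: Williamson ether synthesis on the single free phenol under basic conditions that leave the acetal and the benzyl ether untouched.

**Step 6**
Reactants: 12 4-(benzyloxy)-2,3,5-trimethoxybenzaldehyde diethyl acetal
Product: 13 4-(benzyloxy)-2,3,5-trimethoxybenzaldehyde
Conditions: PPTS (10 mol %), acetone/H2O 9:1, rt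
Reagents that add atoms: water, O
Why: Acid-catalysed acetal hydrolysis is very easy for an electron-rich benzaldehyde acetal and does not touch aryl methyl or benzyl ethers.

**Step 7**
Reactants: 14 2,4,6-trihydroxyacetophenone
Product: 15 1-[2,4-bis(benzyloxy)-6-hydroxyphenyl]ethan-1-one
Conditions: BnBr (2.05 equiv), K2CO3 (2.2 equiv), DMF, rt → 50 °C
Reagents that add atoms: benzyl bromide, BrCc1ccccc1
Why: Selective Williamson benzylation stops at the dibenzyl ether because the last hydroxyl is hydrogen-bonded to the acetyl carbonyl and is the least nucleophilic.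

**Step 8**
Reactants: 13 4-(benzyloxy)-2,3,5-trimethoxybenzaldehyde; 15 1-[2,4-bis(benzyloxy)-6-hydroxyphenyl]ethan-1-one
Product: 16 (E)-1-[2,4-bis(benzyloxy)-6-hydroxyphenyl]-3-[4-(benzyloxy)-2,3,5-trimethoxyphenyl]prop-2-en-1-one
Conditions: KOH (50% aq), EtOH, rt; dilute HCl to pH 5
Reagents that add atoms: none
Why: Claisen–Schmidt condensation of a methyl ketone with a non-enolisable aldehyde, in which dehydration by the E1cB pathway gives the conjugated E enone.

**Step 9**
Reactants: 16 (E)-1-[2,4-bis(benzyloxy)-6-hydroxyphenyl]-3-[4-(benzyloxy)-2,3,5-trimethoxyphenyl]prop-2-en-1-one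
Product: 18 5,7-bis(benzyloxy)-2-[4-(benzyloxy)-2,3,5-trimethoxyphenyl]-4H-chromen-4-one, via flavanone 17 (not isolated)
Conditions: I2 (10 mol %), DMSO, 120 °C; aq Na2S2O3
Reagents that add atoms: none
Why: Iodine-catalysed oxidative cyclisation of a 2'-hydroxychalcone closes ring C by oxa-Michael addition to racemic flavanone 17, whose alpha-iodination and loss of HI give the flavone and erase the C2 centre while DMSO reoxidises HI.

**Step 10**
Reactants: 18 5,7-bis(benzyloxy)-2-[4-(benzyloxy)-2,3,5-trimethoxyphenyl]-4H-chromen-4-one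
Product: 19 5,7,4'-trihydroxy-2',3',5'-trimethoxyflavone
Conditions: H2 (1 atm), 10% Pd/C, THF/MeOH, rt
Reagents that add atoms: none
Why: Catalytic hydrogenolysis removes all three aryl benzyl ethers at once, and the C2–C3 double bond of the chromone is not reduced at atmospheric pressure.

**Compound list**
1 | 3,3-diethoxyprop-1-yne | C#CC(OCC)OCC | starting material
2 | tributyl[(E)-3,3-diethoxyprop-1-enyl]stannane | CCCC[Sn](CCCC)(CCCC)/C=C/C(OCC)OCC | intermediate
3 | dimethyl squarate (3,4-dimethoxycyclobut-3-ene-1,2-dione) | COC1=C(OC)C(=O)C1=O | starting material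
4 | (E)-3,3-diethoxyprop-1-enyllithium | [Li]/C=C/C(OCC)OCC | intermediate
5 | lithium 1-[(E)-3,3-diethoxyprop-1-enyl]-2,3-dimethoxy-4-oxocyclobut-2-en-1-olate (racemic) | [Li+].[O-]C1(/C=C/C(OCC)OCC)C(OC)=C(OC)C1=O | intermediate
6 | 4-[(E)-3,3-diethoxyprop-1-enyl]-2,3,4-trimethoxycyclobut-2-en-1-one (racemic) | O=C1C(OC)=C(OC)C1(OC)/C=C/C(OCC)OCC | intermediate
7 | benzyl alcohol | OCc1ccccc1 | starting material
8 | 3-(benzyloxy)-4-[(E)-3,3-diethoxyprop-1-enyl]-2,4-dimethoxycyclobut-2-en-1-one (racemic) | O=C1C(OC)=C(OCc2ccccc2)C1(OC)/C=C/C(OCC)OCC | intermediate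
9 | (3Z,5E)-3-(benzyloxy)-7,7-diethoxy-2,4-dimethoxyhepta-1,3,5-trien-1-one (dienylketene) | O=C=C(OC)/C(OCc1ccccc1)=C(\C=C\C(OCC)OCC)OC | intermediate
10 | 3-(benzyloxy)-6-(diethoxymethyl)-2,4-dimethoxycyclohexa-2,4-dien-1-one (racemic) | O=C1C(OC)=C(OCc2ccccc2)C(OC)=CC1C(OCC)OCC | intermediate
11 | 4-(benzyloxy)-2-hydroxy-3,5-dimethoxybenzaldehyde diethyl acetal | CCOC(OCC)c1cc(OC)c(OCc2ccccc2)c(OC)c1O | intermediate
12 | 4-(benzyloxy)-2,3,5-trimethoxybenzaldehyde diethyl acetal | CCOC(OCC)c1cc(OC)c(OCc2ccccc2)c(OC)c1OC | intermediate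
13 | 4-(benzyloxy)-2,3,5-trimethoxybenzaldehyde | O=Cc1cc(OC)c(OCc2ccccc2)c(OC)c1OC | intermediate
14 | 2,4,6-trihydroxyacetophenone | CC(=O)c1c(O)cc(O)cc1O | starting material
15 | 1-[2,4-bis(benzyloxy)-6-hydroxyphenyl]ethan-1-one | CC(=O)c1c(O)cc(OCc2ccccc2)cc1OCc1ccccc1 | intermediate
16 | (E)-1-[2,4-bis(benzyloxy)-6-hydroxyphenyl]-3-[4-(benzyloxy)-2,3,5-trimethoxyphenyl]prop-2-en-1-one | O=C(/C=C/c1cc(OC)c(OCc2ccccc2)c(OC)c1OC)c1c(O)cc(OCc2ccccc2)cc1OCc1ccccc1 | intermediate
17 | 5,7-bis(benzyloxy)-2-[4-(benzyloxy)-2,3,5-trimethoxyphenyl]chroman-4-one (racemic) | COc1cc(C2CC(=O)c3c(OCc4ccccc4)cc(OCc4ccccc4)cc3O2)c(OC)c(OC)c1OCc1ccccc1 | intermediate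
18 | 5,7-bis(benzyloxy)-2-[4-(benzyloxy)-2,3,5-trimethoxyphenyl]-4H-chromen-4-one | COc1cc(-c2cc(=O)c3c(OCc4ccccc4)cc(OCc4ccccc4)cc3o2)c(OC)c(OC)c1OCc1ccccc1 | intermediate
19 | 5,7,4'-trihydroxy-2',3',5'-trimethoxyflavone | COc1cc(-c2cc(=O)c3c(O)cc(O)cc3o2)c(OC)c(OC)c1O | target

**Step count**
- Total step count: 10.
- Longest linear sequence: 9 (steps 1 to 6 and 8 to 10, from 1).

**Steps most likely to fail**

**Step 3.**
- *What may go wrong:* The alkoxide may attack the carbonyl carbon instead of C3, and the resulting cyclobutene alkoxide can open with release of ring strain. The exchange is also an equilibrium and may stall before completion.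
- *Fallback:* It uses known chemistry only, sets out from 2 (with 7) and comes back at 13. It gives up marking the oxygen on the four-membered ring and instead differentiates a catechol by acidity.
- Azeotropic esterification of squaric acid with 7 gives dibenzyl squarate F1.
- Vinyllithium 4, generated from 2, adds to it, and methyl triflate capture gives 2,3-bis(benzyloxy)-4-[(E)-3,3-diethoxyprop-1-enyl]-4-methoxycyclobut-2-en-1-one F2.
- The same thermolysis gives 3,4-bis(benzyloxy)-2-hydroxy-5-methoxybenzaldehyde diethyl acetal F3, and MeI/K2CO3 gives 3,4-bis(benzyloxy)-2,5-dimethoxybenzaldehyde diethyl acetal F4.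
- Hydrogenolysis (H2, 10% Pd/C, EtOAc, trace Et3N) gives 3,4-dihydroxy-2,5-dimethoxybenzaldehyde diethyl acetal F5, with the acetal shielding the formyl carbon from reduction. Mild aqueous acid then gives 3,4-dihydroxy-2,5-dimethoxybenzaldehyde F6.
- The hydroxyl para to the formyl group is the more acidic one, so BnBr (1 equiv) with NaHCO3 and NaI in DMF should give 4-(benzyloxy)-3-hydroxy-2,5-dimethoxybenzaldehyde F7.
- Methylation of F7 with MeI/K2CO3 gives 13.

**Step 4.**
- *What may go wrong:* Once the ortho phenol has formed, thermal loss of ethanol from the acetal may erode the material. So may capture of the ketene by product phenol, and air oxidation of the electron-rich ring.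
- *Fallback:* It sets out from 3 and comes back at 13. It keeps the same ring closure but removes the labile group from the thermolysis substrate, so the formyl carbon is added only after ring B exists.
- Vinyllithium (from vinyl bromide and t-BuLi) adds to 3, and methyl triflate capture gives 2,3,4-trimethoxy-4-vinylcyclobut-2-en-1-one F8.
- Exchange as in step 3 gives 3-(benzyloxy)-2,4-dimethoxy-4-vinylcyclobut-2-en-1-one F9, and thermolysis in toluene gives 3-(benzyloxy)-2,4-dimethoxyphenol F10.
- Magnesium-mediated ortho-formylation (MgCl2, Et3N, paraformaldehyde, MeCN, reflux) can only reach the one free ortho position, the future C1'. It gives 4-(benzyloxy)-2-hydroxy-3,5-dimethoxybenzaldehyde F11.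
- Methylation of F11 with MeI/K2CO3 gives 13.

**Step 9.**
- *What may go wrong:* At 120 °C the HI formed may strip benzyl groups, iodine may substitute the electron-rich rings, and dehydrogenation may stop at the flavanone stage.
- *Fallback:* It sets out from 13 and 15 and comes back at 18. It replaces the chalcone route by acyl transfer, so no oxidation of ring C is needed.
- Pinnick oxidation of 13 (NaClO2, NaH2PO4, 2-methylbut-2-ene, t-BuOH/H2O) gives 4-(benzyloxy)-2,3,5-trimethoxybenzoic acid F12.
- Coupling with 15 (EDC·HCl, DMAP, CH2Cl2) gives 2-acetyl-3,5-bis(benzyloxy)phenyl 4-(benzyloxy)-2,3,5-trimethoxybenzoate F13.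
- Baker–Venkataraman rearrangement (LiHMDS, THF, −78 °C → rt) gives 1-[2,4-bis(benzyloxy)-6-hydroxyphenyl]-3-[4-(benzyloxy)-2,3,5-trimethoxyphenyl]propane-1,3-dione F14.
- Cyclodehydration of F14 (cat. TsOH, toluene, 80 °C) gives 18.

**Further compounds**
F1 | step 3 | dibenzyl squarate (3,4-bis(benzyloxy)cyclobut-3-ene-1,2-dione) | O=C1C(=O)C(OCc2ccccc2)=C1OCc1ccccc1
F2 | step 3 | 2,3-bis(benzyloxy)-4-[(E)-3,3-diethoxyprop-1-enyl]-4-methoxycyclobut-2-en-1-one (racemic) | O=C1C(OCc2ccccc2)=C(OCc2ccccc2)C1(OC)/C=C/C(OCC)OCC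
F3 | step 3 | 3,4-bis(benzyloxy)-2-hydroxy-5-methoxybenzaldehyde diethyl acetal | CCOC(OCC)c1cc(OC)c(OCc2ccccc2)c(OCc2ccccc2)c1O
F4 | step 3 | 3,4-bis(benzyloxy)-2,5-dimethoxybenzaldehyde diethyl acetal | CCOC(OCC)c1cc(OC)c(OCc2ccccc2)c(OCc2ccccc2)c1OC
F5 | step 3 | 3,4-dihydroxy-2,5-dimethoxybenzaldehyde diethyl acetal | CCOC(OCC)c1cc(OC)c(O)c(O)c1OC
F6 | step 3 | 3,4-dihydroxy-2,5-dimethoxybenzaldehyde | O=Cc1cc(OC)c(O)c(O)c1OC
F7 | step 3 | 4-(benzyloxy)-3-hydroxy-2,5-dimethoxybenzaldehyde | O=Cc1cc(OC)c(OCc2ccccc2)c(O)c1OC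
F8 | step 4 | 2,3,4-trimethoxy-4-vinylcyclobut-2-en-1-one (racemic) | O=C1C(OC)=C(OC)C1(OC)C=C
F9 | step 4 | 3-(benzyloxy)-2,4-dimethoxy-4-vinylcyclobut-2-en-1-one (racemic) | O=C1C(OC)=C(OCc2ccccc2)C1(OC)C=C
F10 | step 4 | 3-(benzyloxy)-2,4-dimethoxyphenol | COc1ccc(O)c(OC)c1OCc1ccccc1
F11 | step 4 | 4-(benzyloxy)-2-hydroxy-3,5-dimethoxybenzaldehyde | O=Cc1cc(OC)c(OCc2ccccc2)c(OC)c1O
F12 | step 9 | 4-(benzyloxy)-2,3,5-trimethoxybenzoic acid | OC(=O)c1cc(OC)c(OCc2ccccc2)c(OC)c1OC
F13 | step 9 | 2-acetyl-3,5-bis(benzyloxy)phenyl 4-(benzyloxy)-2,3,5-trimethoxybenzoate | CC(=O)c1c(OC(=O)c2cc(OC)c(OCc3ccccc3)c(OC)c2OC)cc(OCc2ccccc2)cc1OCc1ccccc1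
F14 | step 9 | 1-[2,4-bis(benzyloxy)-6-hydroxyphenyl]-3-[4-(benzyloxy)-2,3,5-trimethoxyphenyl]propane-1,3-dione | O=C(CC(=O)c1cc(OC)c(OCc2ccccc2)c(OC)c1OC)c1c(O)cc(OCc2ccccc2)cc1OCc1ccccc1
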